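The ratio c(L)/(c(L) + c(Z)) at the reading is what these flasks are judged by, and it can be read as a clock.

    G + Q → G.Q (k1 = 120 /M/s)
    L ⇌ Z (K2 = 3.1, k2 = 0.062 /s)
    Q + G.Q → Q.G.Q (k3 = 12 /M/s)
    Q.G.Q + X → J (k4 = 130 /M/s)
    Q + Q.G.Q → L (k5 = 200 /M/s)

the same everywhere: X 0.150 mM; time 30 s
- maple: G 0.50 mM (in portions, 4, over 20 s); Q 1.10 equiv; first portion at the start, last at 20 s
- elm: G 0.50 mM (fed, over 20 s); Q 1.10 equiv; all else is in the flask from the start; the feed brings no volume worth counting
- cedar: G 0.50 mM; Q 1.10 equiv (fed, over 20 s); all else is in the flask from the start; the feed brings no volume worth counting
- birch: G 0.50 mM; Q 1.10 equiv; everything together at the start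

- the flask with the highest share of L in L plus Z ("all alike" if they lie within 1.5 percentage points) (maple / elm / cedar / birch / all alike)
- share of L in L plus Z at the end, maple
- share of L in L plus Z at the end, elm
- share of L in L plus Z at the end, cedar
- share of L in L plus Z at the end, birch

**Where does the share go if L is left to itself?** To the equilibrium share of L ⇌ Z, which is 24.4%.

**How fast?** The forward constant and the back constant (forward over K) add, so the distance above that floor falls with a relaxation time of 12.2 s. L of a given age therefore holds the floor plus (one minus the floor) times exp(−age/τ). I call this the L clock.

**Does the clock matter here?** Yes, because τ is shorter than the 30 s run, so the birth date of L shows in the share.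

**Your reckoning for birch?** If birch made L evenly over the whole run, averaging the clock gives 52.5%.

**But is it even?** No. In birch Q.G.Q has to build up first, and its half-life by Q + Q.G.Q → L alone, the other concentrations as charged, is 6.3 s, so I expect birch somewhat above that mark.

**And the fed flasks?** If L were born evenly in the 10.0 s after the feed, the clock gives 76.0%. I take that as a high mark, with maple, elm and cedar somewhere between the two marks and birch lowest. My reckoning stops there, and it does not rank the fed flasks.

**The forecast goes further?** It names cedar, with 64% for maple, 65% for elm, 71% for cedar and 58% for birch. Its ground: “Cedar starves Q early, so bis and L arrive latest”.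

The flasks give cedar as highest, with maple 62.9%, elm 64.8%, cedar 70.7% and birch 58.3%. On the L clock, cedar's share stands for a single age of 5.99 s and birch's for 9.77 s, so the L in cedar reads younger than the L in birch. Cedar left until 2.0 min reads 28.6%, which the clock turns into an age of 35.3 s. Left until 300 s, cedar reads 24.5% and birch 24.5%, which lie inside the margin of 1.5 percentage points.

The numbers were drawn at random within sensible limits; no experiment stands behind them.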